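**Assumptions**
- Dihydroconiferyl alcohol (1) is commercially available.
- Carinol is the acyclic triol in the given SMILES, (2S,3S)-2,3-bis(4-hydroxy-3-methoxybenzyl)butane-1,2,4-triol.

**Retrosynthesis**
- Carinol comes from global hydride reduction of an aldol adduct, an α-hydroxy ester carrying a β-aldehyde.
- That adduct comes from a single enamine-catalysed cross-aldol of 3-(guaiacyl)propanal onto methyl guaiacylpyruvate, which sets both contiguous stereocenters (C3 by the catalyst, C2 by the proposed ketone-face control).
- The aldehyde comes from oxidation of dihydroconiferyl alcohol. The ketoester comes from vanillin by Erlenmeyer azlactone formation, hydrolysis and esterification.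
- No rings are formed. Both guaiacyl units are already present in the building blocks, and the free phenols are carried through unprotected.

---

**Step 1**
Reactants: 1 (dihydroconiferyl alcohol, 4-(3-hydroxypropyl)-2-methoxyphenol)
Product: 2, 3-(4-hydroxy-3-methoxyphenyl)propanal
Conditions: SO3·py, DMSO, Et3N, CH2Cl2, 0 °C
Reagents that add atoms: none
Why: Parikh–Doering oxidation converts the primary alcohol to the aldehyde under mild, low-temperature conditions that leave the free guaiacol untouched. Hypervalent-iodine oxidants such as PIDA can oxidise the guaiacol.

**Step 2**
Reactants: 3 (vanillin), 4 (N-acetylglycine)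
Product: 5, (Z)-4-(4-acetoxy-3-methoxybenzylidene)-2-methyloxazol-5(4H)-one
Conditions: Ac2O, NaOAc, 100 °C, 2 h
Reagents that add atoms: Ac2O, CC(=O)OC(C)=O (acetylates the phenol)
Why: In the Erlenmeyer–Plöchl azlactone synthesis, the in-situ oxazolone condenses with the aldehyde, and the phenol is acetylated at the same time.

**Step 3**
Reactants: 5
Product: 6, 3-(4-hydroxy-3-methoxyphenyl)-2-oxopropanoic acid
Conditions: 3 M aq HCl, reflux, N2, 4 h
Reagents that add atoms: water, O
Why: Acid opens the azlactone, hydrolyses the resulting enamide to the α-keto acid (the standard route to arylpyruvic acids) and also removes the phenol acetate.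

**Step 4**
Reactants: 6
Product: 7, methyl 3-(4-hydroxy-3-methoxyphenyl)-2-oxopropanoate
Conditions: MeOH, cat. H2SO4, reflux, 3 h
Reagents that add atoms: MeOH, CO
Why: Fischer esterification gives the ester. This is needed so that a free carboxylic acid does not protonate and deactivate the amine catalyst in the next step, and so that the ester can later be reduced to CH2OH.

**Step 5**
Reactants: 2 (1.5 equiv, added slowly), 7 (1.0 equiv), 8 ((S)-α,α-diphenylprolinol TMS ether, 20 mol%)
Product: 9, methyl (2S,3R)-2-hydroxy-2,3-bis(4-hydroxy-3-methoxybenzyl)-4-oxobutanoate
Conditions: 8 (20 mol%), PhCO2H (20 mol%), MeCN, 0 °C; aldehyde 2 added by syringe pump over 8 h, then 24 h; cold silica plug, used at once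
Reagents that add atoms: none
Why: Proposed new method: catalyst 8 converts 2 into its (E), s-trans enamine, which attacks the ketone carbonyl of 7 on the enamine face remote from the bulky diarylsilyloxymethyl group. This is the same sense of induction as in (S)-catalysed aldehyde Michael additions, and it gives the R centre at C3 of adduct 9, which becomes the S centre of carinol after reduction because the CIP priorities change. The ketone face, and hence C2, is controlled by a synclinal, acid-assisted, chair-like Houk–List-type arrangement. In it the benzoic acid binds the O=C–C=O unit of the ketoester, and the CO2Me group and the aryl-CH2 group are placed to minimise gauche interactions with the enamine, which should give the required (2S,3R) relative configuration. The closest known reaction type is the amine-catalysed enamine cross-aldol of aldehydes onto activated ketones (isatins, trifluoromethyl ketones, ketomalonates, non-enolisable ketoesters). Here it is extended to an enolisable, partly enolised aryl pyruvate to form an adjacent tertiary carbinol and tertiary carbon. The keto tautomer reacts under Curtin–Hammett control, and slow addition of the aldehyde suppresses its self-aldol.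

**Step 6**
Reactants: 9
Product: 10, (–)-carinol
Conditions: LiAlH4 (6 equiv), THF, 0 °C → rt, 3 h; Fieser work-up, then pH ~5 extraction
Reagents that add atoms: none
Why: LiAlH4 reduces the aldehyde first, which avoids α-epimerisation at C3 and retro-aldol, and then reduces the α-hydroxy ester (chelation-assisted) to the primary alcohol, giving the triol. The two free phenols only consume hydride as phenoxides. Neither stereocenter is altered, because the tertiary C–OH and the CH carry no carbonyl once reduction is complete.

---

**Compound list**

| No. | Name | SMILES | Role |
|---|---|---|---|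
| 1 | Dihydroconiferyl alcohol | COc1cc(CCCO)ccc1O | starting material |
| 2 | 3-(4-Hydroxy-3-methoxyphenyl)propanal | COc1cc(CCC=O)ccc1O | intermediate |
| 3 | Vanillin | COc1cc(C=O)ccc1O | starting material |
| 4 | N-Acetylglycine | CC(=O)NCC(=O)O | starting material |
| 5 | (Z)-4-(4-Acetoxy-3-methoxybenzylidene)-2-methyloxazol-5(4H)-one | CC1=N/C(=C\c2ccc(OC(C)=O)c(OC)c2)C(=O)O1 | intermediate |
| 6 | 3-(4-Hydroxy-3-methoxyphenyl)-2-oxopropanoic acid | COc1cc(CC(=O)C(=O)O)ccc1O | intermediate |
| 7 | Methyl 3-(4-hydroxy-3-methoxyphenyl)-2-oxopropanoate | COc1cc(CC(=O)C(=O)OC)ccc1O | intermediate |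
| 8 | (S)-α,α-Diphenylprolinol TMS ether (organocatalyst) | C[Si](C)(C)OC(c1ccccc1)(c1ccccc1)[C@@H]1CCCN1 | starting material |
| 9 | Methyl (2S,3R)-2-hydroxy-2,3-bis(4-hydroxy-3-methoxybenzyl)-4-oxobutanoate | COc1cc(C[C@@H](C=O)[C@](O)(C(=O)OC)Cc2ccc(O)c(OC)c2)ccc1O | intermediate |
| 10 | (–)-Carinol, (2S,3S)-2,3-bis(4-hydroxy-3-methoxybenzyl)butane-1,2,4-triol | COc1cc(C[C@@H](CO)[C@](O)(CO)Cc2ccc(O)c(OC)c2)ccc1O | target |

**Total steps:** 6. **Longest linear sequence:** 5 (steps 2 → 3 → 4 → 5 → 6).

**Three steps most likely to fail**
1. **Step 5 (proposed new aldol).** The risks are low diastereoselectivity, low reactivity because the ketoester is largely enolised, aldehyde self-aldol, and retro-aldol or dehydration of the adduct.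
   - Fallback: use known lignan-lactone chemistry. Start from an (R)-β-(4-hydroxy-3-methoxybenzyl, protected)-γ-butyrolactone made by Evans-type asymmetric alkylation. Apply Davis-oxaziridine α-hydroxylation, protect the tertiary OH (MOM), and alkylate with the protected vanillyl bromide (LDA, THF, –78 °C), which adds trans to the β-substituent. This trans relationship corresponds to the (2S,3S) configuration of carinol. Then remove the protecting groups and reduce with LiAlH4.
2. **Step 3 (keto acid).** The electron-rich arylpyruvic acid may oxidise, decarboxylate or tar under hot aqueous acid.
   - Fallback: make 7 by a different route. Run a Horner–Wadsworth–Emmons reaction of O-acetylvanillin with trimethyl 2-methoxyphosphonoacetate, then hydrolyse the resulting enol ether with mild aqueous HCl and remove the acetate (K2CO3, MeOH). This gives 7 directly.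
3. **Step 1 (oxidation).** The free phenol may lead to methylthiomethyl (MTM) ether or other over-oxidation by-products.
   - Fallback: obtain 2 from dihydroferulic acid by esterification followed by low-temperature DIBAL-H partial reduction, which avoids oxidants altogether.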